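The route grows ring A of unit 1 (the 7-methoxyflavone joined through C6) onto C8 of unit 2, so the crowded biaryl bond is never made by coupling. The feature used is the C5-OH, C6-aryl, C7-OMe, C8-H sequence of that ring, fused to pyranone ring C along C4a–C8a. In one operation a 2-(diazoacetyl)-6-aryl-4-pyranone becomes its ketene, adds to an 8-(methoxyethynyl)flavone and closes the benzene ring. This delivers the axis, the chelated 5-OH and the 7-OMe together. The alkyne oxygen already bears the final methyl group, not a silyl group. That replaces an acetylide oxidation on a flavone by one Negishi coupling and leaves only debenzylation.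

Key step: step 8

Assumption: the target SMILES has no descriptor for the C6–C8 biaryl axis, so the axis is taken as unspecified and the route gives the racemic atropisomers.

Atom map of step 8: pyranone O1, C2, C3, C4, C5 and C6 become O1, C8a, C4a, C4, C3 and C2 of unit 1. The acyl carbon becomes C5 and the diazo carbon C8. The aryl-bearing alkyne carbon becomes C6 and the methoxy-bearing one C7.

Step 1
Reactants: 1 apigenin
Product: 2 5,7,4'-tri-O-benzylapigenin
Conditions: BnBr (4.5 equiv), K2CO3, DMF, 80 °C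
Reagents that add atoms: benzyl bromide, BrCc1ccccc1
Why: Williamson etherification, in which excess halide and heat also alkylate the chelated 5-OH, whose ether is needed to steer the next iodination to C8 and to keep a phenol away from the ketene of step 8.

Step 2
Reactants: 2 5,7,4'-tri-O-benzylapigenin
Product: 3 8-iodo-5,7,4'-tri-O-benzylapigenin
Conditions: I2, CF3CO2Ag, CH2Cl2, 0 °C to rt
Reagents that add atoms: iodine, II
Why: Electrophilic aromatic iodination, in which the trioxygenated ring A is by far the most electron-rich ring and C8 (between O1 and one benzyloxy group) should be attacked rather than C6 (between two benzyloxy groups), the usual outcome for 5,7-dialkoxyflavones.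

Step 3
Reactants: 3 8-iodo-5,7,4'-tri-O-benzylapigenin; 4 2-chloro-1,1-dimethoxyethane
Product: 7 8-(methoxyethynyl)-5,7,4'-tri-O-benzylapigenin, via lithium methoxyacetylide 5 (not isolated), via chloro(methoxyethynyl)zinc 6 (not isolated)
Conditions: 4 (2 equiv), LiNEt2 (3 equiv per 4, from Et2NH/n-BuLi), THF, 0 °C; ZnCl2, 0 °C; then 3, Pd(PPh3)4 (5 mol %), rt to 45 °C; aq. NaHCO3 work-up, Et3N-deactivated silica
Reagents that add atoms: none
Why: Twofold base-induced elimination (MeOH, then HCl) and deprotonation turn the chloroacetal into the alkoxyacetylide, and after transmetalation a Negishi alkynylation under zerovalent palladium joins it to the aryl iodide, a coupling known for alkoxyethynylzinc halides in which the slim sp nucleophile tolerates both ortho substituents and the mild organozinc leaves the flavone carbonyl alone.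

Step 4
Reactants: 8 4'-(benzyloxy)acetophenone
Product: 9 1-[4-(benzyloxy)phenyl]butane-1,3-dione
Conditions: NaH, EtOAc, THF, 0 °C to reflux; aq. HCl
Reagents that add atoms: ethyl acetate, CCOC(C)=O
Why: Crossed Claisen condensation of the ketone enolate with ethyl acetate, driven to completion by formation of the stabilised 1,3-diketonate.

Step 5
Reactants: 9 1-[4-(benzyloxy)phenyl]butane-1,3-dione; 10 diethyl oxalate
Product: 12 ethyl 6-[4-(benzyloxy)phenyl]-4-oxo-4H-pyran-2-carboxylate, via triketo ester 11 (not isolated)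
Conditions: NaOEt (2.5 equiv), EtOH, reflux; then HCl, EtOH, 60 °C
Reagents that add atoms: none
Why: Claisen condensation under equilibrating alkoxide conditions ends at the terminal methyl group because only that adduct forms a stable dienolate (acylation at the central carbon reverts), and acid then closes the 4-pyranone by cyclodehydration of the 1,3,5-tricarbonyl chain, as in the classical chelidonic acid preparation.

Step 6
Reactants: 12 ethyl 6-[4-(benzyloxy)phenyl]-4-oxo-4H-pyran-2-carboxylate
Product: 13 6-[4-(benzyloxy)phenyl]-4-oxo-4H-pyran-2-carboxylic acid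
Conditions: LiOH·H2O (1.1 equiv), THF/H2O, 0 °C; then 1 M HCl
Reagents that add atoms: lithium hydroxide, [Li+].[OH-]
Why: Saponification of an activated ester, in which one equivalent of cold hydroxide attacks the ester first and any ring-opened tricarbonyl acid recloses on acidification, so the benzyl ether avoids the hot mineral acid otherwise used for such esters.

Step 7
Reactants: 13 6-[4-(benzyloxy)phenyl]-4-oxo-4H-pyran-2-carboxylic acid
Product: 16 2-(2-diazoacetyl)-6-[4-(benzyloxy)phenyl]-4H-pyran-4-one, via acid chloride 14 (not isolated), via C-silyl diazoketone 15 (not isolated)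
Conditions: (COCl)2, cat. DMF, CH2Cl2, 0 °C to rt, concentrate; TMSCHN2 (1.3 equiv), Et3N, THF/MeCN, 0 °C; aq. NaHCO3
Reagents that add atoms: (trimethylsilyl)diazomethane, C[Si](C)(C)C=[N+]=[N-]
Why: Acylation of a diazoalkane by an acid chloride (first stage of the Arndt–Eistert sequence), in which Et3N takes up HCl, the C-silyl group is lost on aqueous work-up, and the bulky reagent at 0 °C should acylate faster than it adds as a dipole to the pyranone C=C bonds.

Step 8
Reactants: 7 8-(methoxyethynyl)-5,7,4'-tri-O-benzylapigenin; 16 2-(2-diazoacetyl)-6-[4-(benzyloxy)phenyl]-4H-pyran-4-one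
Product: 21 4',5'',7'',4'''-tetra-O-benzyl-7-O-methylagathisflavone (free 5-OH), via pyranonylketene 17 (not isolated), via cyclobutenone 18 (not isolated), via dienylketene 19 (not isolated), via cyclohexadienone 20 (not isolated)
Conditions: 7 (1 equiv), 16 (1.5 equiv, added over several hours), blue LEDs (440 nm), degassed dry ClCH2CH2Cl, 25 °C; then 80 °C
Reagents that add atoms: none
Why: Light of 440 nm should be absorbed only by the diazo chromophore of 16, N2 leaves and pyranone C2 shifts to the carbene carbon (Wolff rearrangement, which also makes the future C8–C8a bond) to give ketene 17, whose vinyl arm is the pyranone C2=C3 bond (future C8a=C4a). The aryl-bearing carbon of ynol ether 7 attacks the ketene carbonyl carbon and a (2+2) cycloaddition sets C5–C6 and C7–C8 in cyclobutenone 18, which on heating opens reversibly by 4π electrocyclic cleavage of the former ketene C=C bond to dienylketene 19. Ring A closes by thermal disrotatory 6π electrocyclisation of 19 onto pyranone C3 (C4a–C5), and dienone 20 enolises to the chelated phenol 21. The sequence is the diazoketone form of the Danheiser benzannulation, which is established for vinyl, aryl and heteroaryl diazoketones with alkoxy- and siloxyalkynes. The regiochemistry needed (aryl at C6, OMe at C7) follows from the methoxy group, which makes the flavonyl-bearing alkyne carbon the nucleophile, and the closure has one possible site because the other neighbour of pyranone C2 is O1. No stereocentre survives (C4 of 18 and C4a of 20 are transient) and the axis forms as a racemate; the linear alkyne holds the ortho substituents of unit 2 away from the first bond-forming event, the small methyl group eases crowding around the axis, and visible light spares the flavone and pyranone chromophores.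

Step 9
Reactants: 21 4',5'',7'',4'''-tetra-O-benzyl-7-O-methylagathisflavone
Product: 22 7-O-methylagathisflavone (target)
Conditions: H2 (1 atm), 10% Pd/C, THF/MeOH, rt
Reagents that add atoms: none
Why: Catalytic hydrogenolysis of the four aryl benzyl ethers, under which the flavone C2=C3 bonds and the aryl methyl ether are normally untouched at 1 atm and room temperature.

Compound list
1 | apigenin | O=c1cc(-c2ccc(O)cc2)oc2cc(O)cc(O)c12 | starting material
2 | 5,7-bis(benzyloxy)-2-[4-(benzyloxy)phenyl]-4H-chromen-4-one | O=c1cc(-c2ccc(OCc3ccccc3)cc2)oc2cc(OCc3ccccc3)cc(OCc3ccccc3)c12 | intermediate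
3 | 5,7-bis(benzyloxy)-2-[4-(benzyloxy)phenyl]-8-iodo-4H-chromen-4-one | Ic1c(OCc2ccccc2)cc(OCc2ccccc2)c2c(=O)cc(-c3ccc(OCc4ccccc4)cc3)oc12 | intermediate
4 | 2-chloro-1,1-dimethoxyethane | COC(CCl)OC | starting material
5 | lithium methoxyacetylide | [Li]C#COC | intermediate
6 | chloro(methoxyethynyl)zinc | Cl[Zn]C#COC | intermediate
7 | 5,7-bis(benzyloxy)-2-[4-(benzyloxy)phenyl]-8-(methoxyethynyl)-4H-chromen-4-one | COC#Cc1c(OCc2ccccc2)cc(OCc2ccccc2)c2c(=O)cc(-c3ccc(OCc4ccccc4)cc3)oc12 | intermediate
8 | 4'-(benzyloxy)acetophenone | CC(=O)c1ccc(OCc2ccccc2)cc1 | starting material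
9 | 1-[4-(benzyloxy)phenyl]butane-1,3-dione | CC(=O)CC(=O)c1ccc(OCc2ccccc2)cc1 | intermediate
10 | diethyl oxalate | CCOC(=O)C(=O)OCC | starting material
11 | ethyl 6-[4-(benzyloxy)phenyl]-2,4,6-trioxohexanoate | CCOC(=O)C(=O)CC(=O)CC(=O)c1ccc(OCc2ccccc2)cc1 | intermediate
12 | ethyl 6-[4-(benzyloxy)phenyl]-4-oxo-4H-pyran-2-carboxylate | CCOC(=O)c1cc(=O)cc(-c2ccc(OCc3ccccc3)cc2)o1 | intermediate
13 | 6-[4-(benzyloxy)phenyl]-4-oxo-4H-pyran-2-carboxylic acid | OC(=O)c1cc(=O)cc(-c2ccc(OCc3ccccc3)cc2)o1 | intermediate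
14 | 6-[4-(benzyloxy)phenyl]-4-oxo-4H-pyran-2-carbonyl chloride | ClC(=O)c1cc(=O)cc(-c2ccc(OCc3ccccc3)cc2)o1 | intermediate
15 | 2-[diazo(trimethylsilyl)acetyl]-6-[4-(benzyloxy)phenyl]-4H-pyran-4-one | C[Si](C)(C)C(=[N+]=[N-])C(=O)c1cc(=O)cc(-c2ccc(OCc3ccccc3)cc2)o1 | intermediate
16 | 2-(2-diazoacetyl)-6-[4-(benzyloxy)phenyl]-4H-pyran-4-one | [N-]=[N+]=CC(=O)c1cc(=O)cc(-c2ccc(OCc3ccccc3)cc2)o1 | intermediate
17 | {6-[4-(benzyloxy)phenyl]-4-oxo-4H-pyran-2-yl}ketene | O=C=Cc1cc(=O)cc(-c2ccc(OCc3ccccc3)cc2)o1 | intermediate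
18 | 3-methoxy-2-(tribenzyloxyflavon-8-yl)-4-(6-aryl-4-oxopyran-2-yl)cyclobut-2-en-1-one (racemic at C4) | COC1=C(c2c(OCc3ccccc3)cc(OCc3ccccc3)c3c(=O)cc(-c4ccc(OCc5ccccc5)cc4)oc23)C(=O)C1c1cc(=O)cc(-c2ccc(OCc3ccccc3)cc2)o1 | intermediate
19 | dienylketene, 2-(tribenzyloxyflavon-8-yl)-3-methoxy-4-(6-aryl-4-oxopyran-2-yl)buta-1,3-dien-1-one, pyranonyl group cis to the ketene-bearing carbon | COC(/C(=C=O)c1c(OCc2ccccc2)cc(OCc2ccccc2)c2c(=O)cc(-c3ccc(OCc4ccccc4)cc3)oc12)=C/c1cc(=O)cc(-c2ccc(OCc3ccccc3)cc2)o1 | intermediate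
20 | 4a-H cyclohexadienone, keto tautomer of 21 (racemic at C4a) | COC1=C(c2c(OCc3ccccc3)cc(OCc3ccccc3)c3c(=O)cc(-c4ccc(OCc5ccccc5)cc4)oc23)C(=O)C2C(=O)C=C(c3ccc(OCc4ccccc4)cc3)OC2=C1 | intermediate
21 | 2-[4-(benzyloxy)phenyl]-6-{5,7-bis(benzyloxy)-2-[4-(benzyloxy)phenyl]-4-oxo-4H-chromen-8-yl}-5-hydroxy-7-methoxy-4H-chromen-4-one (racemic axis) | COc1cc2oc(-c3ccc(OCc4ccccc4)cc3)cc(=O)c2c(O)c1-c1c(OCc2ccccc2)cc(OCc2ccccc2)c2c(=O)cc(-c3ccc(OCc4ccccc4)cc3)oc12 | intermediate
22 | 6-[5,7-dihydroxy-2-(4-hydroxyphenyl)-4-oxo-4H-chromen-8-yl]-5-hydroxy-2-(4-hydroxyphenyl)-7-methoxy-4H-chromen-4-one (7-O-methylagathisflavone, CNP0246647.0) | COc1cc2oc(-c3ccc(O)cc3)cc(=O)c2c(O)c1-c1c(O)cc(O)c2c(=O)cc(-c3ccc(O)cc3)oc12 | target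

Total step count: 9
Longest linear sequence: 6 steps (steps 4, 5, 6, 7, 8, 9, from 8 to 22). The apigenin branch contributes 5 steps (steps 1, 2, 3, 8, 9).

Steps most likely to fail

1. Step 8. Several processes could compete:
- The ketene may be lost by dimerisation, by moisture or by acylating the new phenol.
- The diazoketone may add as a dipole to the electron-rich alkyne before it is photolysed.
- The crowded cyclobutenone may resist ring opening and closure.

The fallback gives up the annulation for a conventional hindered biaryl coupling. It sets out from 3 and returns at 21. Miyaura borylation of 3 (B2pin2, PdCl2(dppf), KOAc, dioxane, 90 °C) gives the 8-pinacolboronate F1. Purchased genkwanin F2 is benzylated at the unchelated 4'-OH (BnBr, K2CO3, acetone, reflux) to 4'-O-benzylgenkwanin F3. This is iodinated ortho to the chelated 5-OH (BnMe3NICl2, CaCO3, CH2Cl2/MeOH) to the 6-iodide F4. Suzuki–Miyaura coupling of F1 with F4 (Pd(OAc)2, SPhos, K3PO4, toluene/H2O, 100 °C) then gives 21.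

2. Step 3. The acid-sensitive ynol ether may hydrate or oligomerise during coupling and chromatography, or the elimination to the acetylide may be incomplete. In the fallback the oxygen is put on a finished aryl alkyne and carried as a silyl ether. It sets out from 3 and returns at 21.
- Sonogashira coupling of 3 with ethynyltrimethylsilane (PdCl2(PPh3)2, CuI, Et3N/THF, 50 °C) gives the silylalkyne F5.
- K2CO3 in MeOH/THF gives the terminal alkyne F6.
- LiHMDS followed by lithium tert-butyl peroxide (THF, −78 to 0 °C) oxidises the acetylide to the lithium ynolate F7.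
- TIPSOTf at −78 °C traps F7 as the triisopropylsiloxyalkyne F8.
- F8 and 16 under the conditions of step 8 give the 7-O-triisopropylsilyl biflavone F9.
- TBAF (THF, 0 °C) frees the 5,7-diol F10.
- MeI with K2CO3 in acetone methylates only the unchelated 7-OH to give 21.

3. Step 7. The diazoalkane may add as a dipole to the electron-poor pyranone, or the chlorinating agent may activate the ring carbonyl. The fallback installs the diazo group by diazo transfer instead of acylation. It sets out from 9 and returns at 16. The dianion of 9 (NaH, then n-BuLi, THF) is acylated at the terminal carbon with ethyl 2,2-diethoxypropanoate to the ketal triketone F11. Aqueous HCl in THF closes the pyranone and removes the ketal to give the 2-acetylpyranone F12. LiHMDS and CF3CO2CH2CF3 (THF, −78 °C) give the trifluoroacetyl diketone F13. Detrifluoroacetylative diazo transfer (MsN3, Et3N, H2O, MeCN) then delivers 16.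

Further compounds
F1 | step 8 | 5,7-bis(benzyloxy)-2-[4-(benzyloxy)phenyl]-8-(4,4,5,5-tetramethyl-1,3,2-dioxaborolan-2-yl)-4H-chromen-4-one | CC1(C)OB(OC1(C)C)c1c(OCc2ccccc2)cc(OCc2ccccc2)c2c(=O)cc(-c3ccc(OCc4ccccc4)cc3)oc12
F2 | step 8 | genkwanin (purchased) | COc1cc(O)c2c(=O)cc(-c3ccc(O)cc3)oc2c1
F3 | step 8 | 4'-O-benzylgenkwanin | COc1cc(O)c2c(=O)cc(-c3ccc(OCc4ccccc4)cc3)oc2c1
F4 | step 8 | 2-[4-(benzyloxy)phenyl]-5-hydroxy-6-iodo-7-methoxy-4H-chromen-4-one | COc1cc2oc(-c3ccc(OCc4ccccc4)cc3)cc(=O)c2c(O)c1I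
F5 | step 3 | 5,7-bis(benzyloxy)-2-[4-(benzyloxy)phenyl]-8-[(trimethylsilyl)ethynyl]-4H-chromen-4-one | C[Si](C)(C)C#Cc1c(OCc2ccccc2)cc(OCc2ccccc2)c2c(=O)cc(-c3ccc(OCc4ccccc4)cc3)oc12
F6 | step 3 | 5,7-bis(benzyloxy)-2-[4-(benzyloxy)phenyl]-8-ethynyl-4H-chromen-4-one | C#Cc1c(OCc2ccccc2)cc(OCc2ccccc2)c2c(=O)cc(-c3ccc(OCc4ccccc4)cc3)oc12
F7 | step 3 | lithium ynolate of F6 | [Li]OC#Cc1c(OCc2ccccc2)cc(OCc2ccccc2)c2c(=O)cc(-c3ccc(OCc4ccccc4)cc3)oc12
F8 | step 3 | 5,7-bis(benzyloxy)-2-[4-(benzyloxy)phenyl]-8-[(triisopropylsilyloxy)ethynyl]-4H-chromen-4-one | CC(C)[Si](C(C)C)(C(C)C)OC#Cc1c(OCc2ccccc2)cc(OCc2ccccc2)c2c(=O)cc(-c3ccc(OCc4ccccc4)cc3)oc12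
F9 | step 3 | tetra-O-benzyl-7-O-(triisopropylsilyl)agathisflavone with free 5-OH | CC(C)[Si](C(C)C)(C(C)C)Oc1cc2oc(-c3ccc(OCc4ccccc4)cc3)cc(=O)c2c(O)c1-c1c(OCc2ccccc2)cc(OCc2ccccc2)c2c(=O)cc(-c3ccc(OCc4ccccc4)cc3)oc12
F10 | step 3 | 4',5'',7'',4'''-tetra-O-benzylagathisflavone (5,7-diol) | Oc1cc2oc(-c3ccc(OCc4ccccc4)cc3)cc(=O)c2c(O)c1-c1c(OCc2ccccc2)cc(OCc2ccccc2)c2c(=O)cc(-c3ccc(OCc4ccccc4)cc3)oc12
F11 | step 7 | 1-[4-(benzyloxy)phenyl]-6,6-diethoxyheptane-1,3,5-trione | CCOC(C)(OCC)C(=O)CC(=O)CC(=O)c1ccc(OCc2ccccc2)cc1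
F12 | step 7 | 2-acetyl-6-[4-(benzyloxy)phenyl]-4H-pyran-4-one | CC(=O)c1cc(=O)cc(-c2ccc(OCc3ccccc3)cc2)o1
F13 | step 7 | 1-{6-[4-(benzyloxy)phenyl]-4-oxo-4H-pyran-2-yl}-4,4,4-trifluorobutane-1,3-dione | O=C(CC(=O)C(F)(F)F)c1cc(=O)cc(-c2ccc(OCc3ccccc3)cc2)o1
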